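**Retrosynthetic overview**

1. Ring C / ring B: the C2–C1' bond is cut last. A Rh-catalysed asymmetric 1,4-arylation of an 8-lavandulylchromone sets C2 (S) on a pyranone ring that is already in place.
2. Lavandulyl chain on C8 (C1''H2–C2''H(C8''(Me)=C9''H2)–C3''H2–C4''H=C5''Me2): C4''=C5'' comes from a Wittig reaction on a C4'' aldehyde. That aldehyde is released from a temporary seven-membered aryl lactone O7–C4''(=O), a ring that is not in the target.
3. Key cut C1''–C2'' (made together with the temporary O7–C4'' bond): the O7–C7=C8–C1'' array of ring A is an ortho-quinone methide retron. An NHC-homoenolate formal [4+3] annulation of this quinone methide with (E)-4-methylpenta-2,4-dienal closes the lactone, brings in C2''–C4'' and the intact isopropenyl group, and sets C2''.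
4. Ring order: chromone pyranone ring (step 1), temporary oxepinone (closed in step 5, opened in step 6), C2 stereocentre on ring C (step 9).

Key step: step 5

Remark: the target is taken as (2S,2''R), as the SMILES encodes. For each chiral catalyst the antipode that gives the configuration drawn is used (both antipodes are available), and the sense of induction is to be checked on the first run.

**Route**

Step 1
Reactants: 1 1-(2,4-dihydroxy-6-methoxyphenyl)ethan-1-one
Product: 3 7-hydroxy-5-methoxy-4H-chromen-4-one, via enaminone 2 (not isolated)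
Conditions: Me2NCH(OMe)2 (1.5 equiv), PhMe, 80 °C; then conc. HCl, CH2Cl2, 40 °C
Reagents that add atoms: N,N-dimethylformamide dimethyl acetal, COC(OC)N(C)C
Why: Condensation of the methyl ketone with the amide acetal gives the enaminone, and acid then drives addition of the ortho-OH and loss of dimethylamine (enaminone route to chromones); only the 2-OH can reach the enaminone carbon, so the 4-OH becomes 7-OH and the 6-OMe becomes 5-OMe.

Step 2
Reactants: 3 7-hydroxy-5-methoxy-4H-chromen-4-one
Product: 4 8-[(dimethylamino)methyl]-7-hydroxy-5-methoxy-4H-chromen-4-one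
Conditions: CH2(NMe2)2 (1.1 equiv), 1,4-dioxane, 80 °C
Reagents that add atoms: bis(dimethylamino)methane, CN(C)CN(C)C
Why: Mannich aminomethylation should occur at C8, which is ortho to the 7-OH and para to the 5-OMe and is the usual site of electrophilic attack on 7-hydroxychromones; the phenoxide formed by the amine also shields the pyranone from amine addition.

Step 3
Reactants: 4 8-[(dimethylamino)methyl]-7-hydroxy-5-methoxy-4H-chromen-4-one
Product: 5 (7-hydroxy-5-methoxy-4-oxo-4H-chromen-8-yl)-N,N,N-trimethylmethanaminium iodide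
Conditions: MeI (3 equiv), acetone, 23 °C, dark; filtration
Reagents that add atoms: iodomethane, CI
Why: N-Quaternisation (Menshutkin reaction) of the benzylic amine, which is far more nucleophilic than the acidic phenol, turns the amine into a leaving group for later release of the quinone methide.

Step 4
Reactants: 6 methacrolein (2-methylprop-2-enal); 7 (triphenylphosphoranylidene)acetaldehyde
Product: 8 (2E)-4-methylpenta-2,4-dienal
Conditions: PhMe, 70 °C (sealed), 6 in excess, cat. BHT; distillation
Reagents that add atoms: none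
Why: Wittig olefination with the stabilised formylmethylene ylide should give the (E)-enal, and the excess of volatile 6 limits a second homologation.

Step 5
Reactants: 5 (7-hydroxy-5-methoxy-4-oxo-4H-chromen-8-yl)-N,N,N-trimethylmethanaminium iodide; 8 (2E)-4-methylpenta-2,4-dienal
Product: 10 chromone-fused (4S)-4-(prop-1-en-2-yl)-4,5-dihydro-1-benzoxepin-2(3H)-one (lactone O = O7; C5H2 on C8; 5-OMe kept), via ortho-quinone methide 9 (not isolated)
Conditions: chiral aminoindanol-derived N-mesityl triazolium BF4 (15 mol %), Cs2CO3 (1.3 equiv), 4 Å MS, THF, 23 → 40 °C, 5 added in portions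
Reagents that add atoms: none
Why: Base converts 5 into its phenoxide betaine, which loses trimethylamine to release the ring-A ortho-quinone methide 9 slowly, while the triazolylidene adds to 8 to give a dienyl amino-enol (homoenolate equivalent) whose β-carbon (future C2'') attacks the exocyclic C1'' of 9 with re-aromatisation of ring A. The closest known reaction type is the NHC-catalysed enantioselective formal [4+3] annulation of enals with ortho-quinone methides generated in situ, which gives 4-substituted 4,5-dihydro-1-benzoxepin-2(3H)-ones. The seven-membered ring is closed after the intermolecular C–C bond formation by O-acylation: the O7 phenoxide attacks the acyl azolium carbon (lactonisation) and releases the carbene. The only new stereocentre, C2'' (C4 of the oxepinone, S), is set in the C–C bond-forming step by the aminoindanol backbone of the catalyst, which shields one face of the (E)-configured homoenolate, and because it is β to the carbonyl it cannot epimerise by enolisation later. The step needs β- and not δ-attack of the dienyl homoenolate, which is the usual site of reaction of NHC-bound dienals and the only one that leads to a lactone able to turn the catalyst over. It also needs capture of 9 by the homoenolate before 9 oligomerises or adds the free carbene, which the slow, base-gated release from the sparingly soluble salt should secure; the ring-A position is already fixed because the methide carbon sits on C8.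

Step 6
Reactants: 10 chromone-fused (4S)-4-(prop-1-en-2-yl)-4,5-dihydro-1-benzoxepin-2(3H)-one
Product: 11 (3S)-3-[(7-hydroxy-5-methoxy-4-oxo-4H-chromen-8-yl)methyl]-4-methylpent-4-enal
Conditions: DIBAL-H (1.1 equiv), CH2Cl2, −78 °C; MeOH, then aq. Rochelle salt
Reagents that add atoms: none
Why: DIBAL-H half-reduction of the activated aryl lactone should stop at the aluminium hemiacetal at −78 °C and give the aldehyde and the free 7-OH on work-up, the chromone carbonyl (a vinylogous ester) being much less electrophilic.

Step 7
Reactants: 11 (3S)-3-[(7-hydroxy-5-methoxy-4-oxo-4H-chromen-8-yl)methyl]-4-methylpent-4-enal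
Product: 12 7-hydroxy-5-methoxy-8-[(2R)-5-methyl-2-(prop-1-en-2-yl)hex-4-en-1-yl]-4H-chromen-4-one
Conditions: i-PrPPh3I (3.2 equiv), n-BuLi (3.0 equiv), THF, 0 °C; then 11, −78 → 23 °C; aq. NH4Cl
Reagents that add atoms: isopropyltriphenylphosphonium iodide, CC(C)[P+](c1ccccc1)(c1ccccc1)c1ccccc1.[I-]
Why: Wittig olefination with the non-stabilised isopropylidene ylide builds the C4''=C5'' alkene without an E/Z issue; the first equivalent deprotonates the 7-OH, which deactivates the chromone towards the ylide, and C2'' is not acidic.

Step 8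
Reactants: 12 7-hydroxy-5-methoxy-8-[(2R)-5-methyl-2-(prop-1-en-2-yl)hex-4-en-1-yl]-4H-chromen-4-one
Product: 13 5-methoxy-7-(methoxymethoxy)-8-[(2R)-5-methyl-2-(prop-1-en-2-yl)hex-4-en-1-yl]-4H-chromen-4-one
Conditions: MOMCl (1.5 equiv), K2CO3, acetone, 0 → 23 °C
Reagents that add atoms: chloromethyl methyl ether, COCCl
Why: O-Alkylation (Williamson type) of the acidic 7-OH removes the proton that would quench the aryl-rhodium species in step 9, and one acid treatment can later remove both MOM groups.

Step 9
Reactants: 13 5-methoxy-7-(methoxymethoxy)-8-[(2R)-5-methyl-2-(prop-1-en-2-yl)hex-4-en-1-yl]-4H-chromen-4-one; 14 [2-(methoxymethoxy)phenyl]boronic acid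
Product: 15 (2S)-5-methoxy-7-(methoxymethoxy)-2-[2-(methoxymethoxy)phenyl]-8-[(2R)-5-methyl-2-(prop-1-en-2-yl)hex-4-en-1-yl]-2,3-dihydro-4H-chromen-4-one
Conditions: [Rh(OH)(L*)]2 (3 mol % Rh; L* = electron-poor MeO-BIPHEP-type bisphosphine with P(3,4,5-F3C6H2)2 groups), 14 (3 equiv), CH2Cl2/H2O, 30 °C, no added base
Reagents that add atoms: none
Why: Rh(I)-catalysed asymmetric 1,4-addition of the arylboronic acid (Hayashi–Miyaura reaction) to C2=C3 of the chromone sets C2 (S) by enantioface-selective carbometallation under control of the chiral bisphosphine, the remote C2'' having no influence, and the base-free conditions avoid retro-oxa-Michael opening of the flavanone.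

Step 10
Reactants: 15 (2S)-5-methoxy-7-(methoxymethoxy)-2-[2-(methoxymethoxy)phenyl]-8-[(2R)-5-methyl-2-(prop-1-en-2-yl)hex-4-en-1-yl]-2,3-dihydro-4H-chromen-4-one
Product: 16 kushenol R, (2S)-7-hydroxy-2-(2-hydroxyphenyl)-5-methoxy-8-[(2R)-5-methyl-2-(prop-1-en-2-yl)hex-4-en-1-yl]-2,3-dihydro-4H-chromen-4-one
Conditions: 2 M HCl (aq)/MeOH–THF, 23 → 40 °C, monitored
Reagents that add atoms: none
Why: Acid-catalysed acetal cleavage of both MOM ethers under mild conditions should leave the lavandulyl alkenes and the flavanone ring intact, so C2 and C2'' keep their configuration.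

**Compound list**

1 | 1-(2,4-dihydroxy-6-methoxyphenyl)ethan-1-one | CC(=O)c1c(O)cc(O)cc1OC | starting material
2 | (E)-3-(dimethylamino)-1-(2,4-dihydroxy-6-methoxyphenyl)prop-2-en-1-one | CN(C)/C=C/C(=O)c1c(O)cc(O)cc1OC | intermediate
3 | 7-hydroxy-5-methoxy-4H-chromen-4-one | COc1cc(O)cc2occc(=O)c12 | intermediate
4 | 8-[(dimethylamino)methyl]-7-hydroxy-5-methoxy-4H-chromen-4-one | COc1cc(O)c(CN(C)C)c2occc(=O)c12 | intermediate
5 | (7-hydroxy-5-methoxy-4-oxo-4H-chromen-8-yl)-N,N,N-trimethylmethanaminium iodide | COc1cc(O)c(C[N+](C)(C)C)c2occc(=O)c12.[I-] | intermediate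
6 | methacrolein (2-methylprop-2-enal) | CC(=C)C=O | starting material
7 | (triphenylphosphoranylidene)acetaldehyde | O=CC=P(c1ccccc1)(c1ccccc1)c1ccccc1 | starting material
8 | (2E)-4-methylpenta-2,4-dienal | C=C(C)/C=C/C=O | intermediate
9 | 5-methoxy-8-methylidene-4H-chromene-4,7(8H)-dione (ring-A ortho-quinone methide) | C=C1C(=O)C=C(OC)C2=C1OC=CC2=O | intermediate
10 | chromone-fused (4S)-4-(prop-1-en-2-yl)-4,5-dihydro-1-benzoxepin-2(3H)-one: 5-methoxychromone with O7 and C8 bridged by –C(=O)–CH2–CH(isopropenyl)–CH2– (acyl on O7; CH2 on C8) | C=C(C)[C@@H]1CC(=O)Oc2cc(OC)c3c(=O)ccoc3c2C1 | intermediate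
11 | (3S)-3-[(7-hydroxy-5-methoxy-4-oxo-4H-chromen-8-yl)methyl]-4-methylpent-4-enal | C=C(C)[C@H](CC=O)Cc1c(O)cc(OC)c2c(=O)ccoc12 | intermediate
12 | 7-hydroxy-5-methoxy-8-[(2R)-5-methyl-2-(prop-1-en-2-yl)hex-4-en-1-yl]-4H-chromen-4-one | C=C(C)[C@H](CC=C(C)C)Cc1c(O)cc(OC)c2c(=O)ccoc12 | intermediate
13 | 5-methoxy-7-(methoxymethoxy)-8-[(2R)-5-methyl-2-(prop-1-en-2-yl)hex-4-en-1-yl]-4H-chromen-4-one | C=C(C)[C@H](CC=C(C)C)Cc1c(OCOC)cc(OC)c2c(=O)ccoc12 | intermediate
14 | [2-(methoxymethoxy)phenyl]boronic acid | COCOc1ccccc1B(O)O | starting material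
15 | (2S)-5-methoxy-7-(methoxymethoxy)-2-[2-(methoxymethoxy)phenyl]-8-[(2R)-5-methyl-2-(prop-1-en-2-yl)hex-4-en-1-yl]-2,3-dihydro-4H-chromen-4-one | C=C(C)[C@H](CC=C(C)C)Cc1c(OCOC)cc(OC)c2c1O[C@H](c1ccccc1OCOC)CC2=O | intermediate
16 | kushenol R, (2S)-7-hydroxy-2-(2-hydroxyphenyl)-5-methoxy-8-[(2R)-5-methyl-2-(prop-1-en-2-yl)hex-4-en-1-yl]-2,3-dihydro-4H-chromen-4-one | C=C(C)[C@H](CC=C(C)C)Cc1c(O)cc(OC)c2c1O[C@H](c1ccccc1O)CC2=O | target

**Step count and risks**

Total step count: 10. Longest linear sequence: 9 steps (1, 2, 3, 5, 6, 7, 8, 9, 10).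

Steps most likely to fail:

Step 5. The transient quinone methide may be consumed by oligomerisation or by addition of the free carbene before the homoenolate reaches it. The dienyl homoenolate may also react at its δ-terminus, or facial control at the unhindered CH2 acceptor may be poor. The fallback sets out from 3 and returns at 13, and replaces the annulation by an sp3–sp2 cross-coupling of a chain that already carries the stereocentre. Iodination of 3 with N-iodosuccinimide at C8 gives 8-iodo-7-hydroxy-5-methoxy-4H-chromen-4-one F1, and MOMCl/K2CO3 gives 8-iodo-5-methoxy-7-(methoxymethoxy)-4H-chromen-4-one F2. In parallel, (S)-lavandulol F3 (from commercial racemic lavandulol by lipase-mediated kinetic resolution; it has the same spatial arrangement as the (2R)-lavandulyl group of the target) is converted with PPh3/I2/imidazole into (S)-lavandulyl iodide F4, and zinc insertion gives [(2S)-5-methyl-2-(prop-1-en-2-yl)hex-4-en-1-yl]zinc iodide F5. Negishi coupling of F2 with F5 (Pd/biarylphosphine, THF) gives 13.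

Step 9. Transmetallation and insertion of the ortho-substituted aryl group may be slow on a chromone that is deactivated by the 5-OMe and crowded at C8; protodeboronation may then win, or enantioface control may be eroded. The fallback sets out from 13 and returns at 15, and sets C2 by hydride delivery instead of aryl delivery. Pd(II)-catalysed oxidative C2-arylation of 13 with 14 (oxidative Heck type, O2 or a quinone as oxidant) gives 5-methoxy-7-(methoxymethoxy)-2-[2-(methoxymethoxy)phenyl]-8-[(2R)-5-methyl-2-(prop-1-en-2-yl)hex-4-en-1-yl]-4H-chromen-4-one F7. Copper hydride-catalysed asymmetric conjugate reduction of this flavone (Cu(OAc)2, chiral bisphosphine, silane, t-BuOH), which leaves the isolated alkenes alone, gives 15.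

Step 6. The aluminium hemiacetal may collapse early, because the 7-oxychromone is a good leaving group, and the freed aldehyde is then over-reduced; hydride may also add to the chromone carbonyl. The fallback sets out from 10 and returns at 11, and avoids metal hydrides. Thiolysis of the activated aryl lactone with EtSH/Et3N gives S-ethyl (3S)-3-[(7-hydroxy-5-methoxy-4-oxo-4H-chromen-8-yl)methyl]-4-methylpent-4-enethioate F6. Fukuyama reduction (Et3SiH, Pd/C, acetone, 23 °C) of this thioester gives 11.

**Further compounds**

F1 | step 5 | 8-iodo-7-hydroxy-5-methoxy-4H-chromen-4-one | COc1cc(O)c(I)c2occc(=O)c12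
F2 | step 5 | 8-iodo-5-methoxy-7-(methoxymethoxy)-4H-chromen-4-one | COCOc1cc(OC)c2c(=O)ccoc2c1I
F3 | step 5 | (S)-lavandulol, (2S)-5-methyl-2-(prop-1-en-2-yl)hex-4-en-1-ol | C=C(C)[C@H](CC=C(C)C)CO
F4 | step 5 | (S)-lavandulyl iodide, (3S)-3-(iodomethyl)-2,6-dimethylhepta-1,5-diene | C=C(C)[C@H](CC=C(C)C)CI
F5 | step 5 | [(2S)-5-methyl-2-(prop-1-en-2-yl)hex-4-en-1-yl]zinc iodide | C=C(C)[C@H](CC=C(C)C)C[Zn]I
F6 | step 6 | S-ethyl (3S)-3-[(7-hydroxy-5-methoxy-4-oxo-4H-chromen-8-yl)methyl]-4-methylpent-4-enethioate | C=C(C)[C@H](CC(=O)SCC)Cc1c(O)cc(OC)c2c(=O)ccoc12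
F7 | step 9 | 5-methoxy-7-(methoxymethoxy)-2-[2-(methoxymethoxy)phenyl]-8-[(2R)-5-methyl-2-(prop-1-en-2-yl)hex-4-en-1-yl]-4H-chromen-4-one | C=C(C)[C@H](CC=C(C)C)Cc1c(OCOC)cc(OC)c2c(=O)cc(-c3ccccc3OCOC)oc12
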